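**Slow finish.** The north flask is a kinetic resolution, and its excess arrives late. You have a racemate, a single-handed catalyst and a gas held at 6.2 mM, and the north flask has been followed for a while.

| flask | left-handed substrate | right-handed substrate | gas | catalyst | remark | time |
|---|---|---|---|---|---|---|
| north | 0.050 M | 0.050 M | 6.2 mM (held) | 7.5 mM | the very flask that is asked about, followed so far |  |
| north-west | 0.050 M | 0.050 M | 6.2 mM (held) | 3.8 mM | run made earlier |  |
| flask | 0.050 M | 0.050 M | 6.2 mM (held) | 7.5 mM |  | 1.0 h |

| run | time / min | right-handed substrate / % | left-handed substrate / % |
|---|---|---|---|
| north | 4.00 | 49 | 40 |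
| north | 8.00 | 49 | 30 |
| north | 12.0 | 51 | 22 |
| north | 15.0 | 50 | 22 |
| north | 20.0 | 49 | 17 |
| north | 25.0 | 48 | 11 |
| north | 30.0 | 50 | 4 |
| north-west | 6.00 | 53 | 40 |
| north-west | 12.0 | 49 | 30 |
| north-west | 20.0 | 52 | 24 |
| north-west | 25.0 | 49 | 25 |
| north-west | 30.0 | 52 | 18 |
| north-west | 40.0 | 51 | 13 |

(readings scatter by 1.5 percentage points)

- whether the excess of right-handed substrate over left-handed substrate among what is left of the two reaches 80% by 1.0 h (yes / no)
- the highest excess of right-handed substrate over left-handed substrate among what is left of the two up to 1.0 h

- catalyst is single-handed; left-handed substrate and right-handed substrate are mirror images of each other, charged as a racemate, each of them at the stated concentration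
- at the start none of the gas is in solution

**Odd pair.** In the north run at 25.0 min, the readings put 78.0% of the left-handed substrate charged as gone, yet the excess of right-handed substrate at just 62.7%.

**Clearing it.** The right-handed readings stay around their charge, so let f be c(left-handed substrate) over c(right-handed substrate). The excess is then one minus f over one plus f, and reaching 80% takes f down to 0.111. With the right-handed substrate at its charge, 80% therefore asks for 88.9% of the left-handed substrate to be gone, and the 78.0% read in the north run is less than that.

**My reckoning.** From that reading I take 16.5 min as the clearing time, the time in which the left-handed substrate falls by the factor e, treated as pseudo-first-order. Reaching 80% takes 2.20 clearing times, which is 36.3 min. For 1.0 h I reckon the excess at 94.9%, with the right-handed substrate taken as staying at its charge.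

**Second flask.** The north-west run at 30.0 min gives a clearing time of 29.4 min. That predicts 12.8% left-handed substrate at 40.0 min, and the reading there is 13%.

**The result.** The forecast says yes with a top of 95%, holding that “within scatter only the left-handed one reacts”. The flask gives yes and 94.9%.

    gas ⇌ reagent, rate k1*(csat - [reagent]) (kL = 1.91 min⁻¹)
    left-handed product ⇌ right-handed product (k = 0.136 min⁻¹)
    reagent + catalyst + right-handed substrate → catalyst + right-handed product (k = 24.6 L² mol⁻² min⁻¹)
    catalyst ⇌ dormant form (K = 0.658, k = 0.0295 min⁻¹)
    reagent + catalyst + left-handed substrate → catalyst + left-handed product (k = 2110 L² mol⁻² min⁻¹)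

**What stood.** The flask reached 80% at 35.3 min, which is 2.14 clearing times of 16.5 min. At 0.159 h the flask's reagent was used on the left-handed substrate 47 times as fast as on the right-handed substrate, and when the excess reached 80% the right-handed substrate still stood at 48.7% of the two charged together.

The readings come from a simulation for an exercise, and the scatter is random.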